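**Retrosynthetic overview**
1. I read the target as a hidden 3,3'-diprenyl-2,2'-biphenol, because 4'-OH and 7''-OH flank the 3'–8'' axis and each has a prenyl group on its other ortho carbon. Both prenyls are removed together by a retro double aromatic Claisen, giving the 4',7''-bis(1,1-dimethylallyl) ether.
2. The same two oxygens are then tied together as a tBu2Si bridge. A retro intramolecular Pd C–H arylation (8''-I onto either of the two equivalent ortho C–H bonds of ring B) gives an unsymmetrical bis(aryloxy)silane.
3. The silane comes from 8-iodo-5,4'-di-O-acetylapigenin and 7-O-MOM-apigenin, both made from apigenin through its innate 7-OH selectivity.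
4. The route avoids the obvious disconnection, an intermolecular Suzuki union of an 8-halo-6-prenylflavone with a 3'-boryl-5'-prenylflavone.
5. Ring order: all six rings of the target are bought as two molecules of apigenin. The only ring made is the sacrificial seven-membered dioxasilepine, closed in step 6 and opened in step 7.

Assumption: the SMILES has no stereodescriptor (no stereocentre, no E/Z alkene). The axis carries only three small ortho groups (OH, OH, ring O) and is unassigned, so I treat it as configurationally labile and there is no stereochemical element to control.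

**Step 1**
Reactants: 1 apigenin (5,7,4'-trihydroxyflavone)
Product: 2 apigenin 5,7,4'-triacetate
Conditions: Ac2O (6 equiv), pyridine, DMAP (cat.), 50 °C
Reagents that add atoms: acetic anhydride, CC(=O)OC(C)=O
Why: This is exhaustive DMAP-catalysed O-acylation, and gentle heating also acetylates the chelated 5-OH.

**Step 2**
Reactants: 2 apigenin triacetate
Product: 3 5,4'-di-O-acetylapigenin (7-OH free)
Conditions: PhSH (1.3 equiv), imidazole (0.4 equiv), NMP, 0 °C → rt
Reagents that add atoms: none
Why: This is a regioselective thiolate-mediated deacylation, since the 7-acetate releases the best leaving phenoxide (para to C4=O) and is cleaved first while the 5- and 4'-acetates survive.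

**Step 3**
Reactants: 3 5,4'-di-O-acetylapigenin
Product: 4 8-iodo-5,4'-di-O-acetylapigenin (7-OH free, iodine at C8)
Conditions: NIS (1.05 equiv), TFA (10 mol %), MeCN–CH2Cl2, 0 °C, dark
Reagents that add atoms: N-iodosuccinimide, O=C1CCC(=O)N1I
Why: This is an SEAr iodination ortho to the only free phenol, with C8 preferred over C6 by the usual 7-hydroxychromone bond fixation and because C6 is crowded by the 5-OAc; the acetylated ring B is too deactivated to react.

**Step 4**
Reactants: 1 apigenin
Product: 5 7-O-(methoxymethyl)apigenin (5-OH and 4'-OH free)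
Conditions: MOMCl (1.05 equiv), K2CO3 (1.1 equiv), DMF, 0 °C → rt
Reagents that add atoms: chloromethyl methyl ether, COCCl
Why: This is a Williamson-type alkylation under limiting base, in which the most acidic 7-OH ionises first, the 4'-OH is weaker and the 5-OH is chelated, so the 7-mono-ether dominates and the minor bis-ether is removed by chromatography.

**Step 5**
Reactants: 4 8-iodo-5,4'-di-O-acetylapigenin; 5 7-O-MOM-apigenin
Product: 6 unsymmetrical di-tert-butyl-bis(aryloxy)silane, with O7 of 4 and O4' of 5 joined through Si(tBu)2
Conditions: 4, tBu2Si(OTf)2 (1.0 equiv), 2,6-lutidine, CH2Cl2, −78 → 0 °C; then 5, imidazole, DMF, 0 → 40 °C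
Reagents that add atoms: di-tert-butylsilyl bis(triflate), CC(C)(C)[Si](OS(=O)(=O)C(F)(F)F)(OS(=O)(=O)C(F)(F)F)C(C)(C)C
Why: This is a sequential silyl triflate substitution in which the hindered iodophenol meets the very reactive bis-triflate first and stops at the mono-triflate for steric reasons, the unhindered 4'-OH of 5 then performs the harder second displacement, and the chelated 5-OH does not compete.

**Step 6 (key step 1)**
Reactants: 6 bis(aryloxy)silane
Product: 7 4',7''-O,O-(di-tert-butylsilanediyl)-5'',4'''-di-O-acetyl-7-O-MOM-amentoflavone (new C3'–C8'' bond inside a seven-membered dibenzo[1,3,2]dioxasilepine)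
Conditions: Pd(OAc)2 (10 mol %), PCy3·HBF4 (20 mol %), CsOPiv (2.5 equiv), 4 Å MS, PhMe (0.01 M), 110 °C
Reagents that add atoms: none
Why: This is a silicon-tethered intramolecular direct arylation (concerted metalation–deprotonation), a known route to unsymmetrical o,o'-biphenols, in which the tether enforces cross-selectivity, the two reachable C–H bonds of ring B are equivalent, and anhydrous pivalate in toluene is mild toward the acetates, the MOM ether and the silyl ethers.

**Step 7**
Reactants: 7 silylene-bridged biflavone
Product: 8 5'',4'''-di-O-acetyl-7-O-MOM-amentoflavone (4'-OH and 7''-OH freed; chelated 5-OH also free)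
Conditions: Et3N·3HF (5 equiv), THF, 0 °C → rt
Reagents that add atoms: none
Why: This is a buffered fluoride desilylation that cleaves only the Si–O bonds, so exactly the two phenols flanking the axis are unmasked and the acetates and MOM ether are kept.

**Step 8**
Reactants: 9 2-methylbut-3-en-2-ol
Product: 10 tert-butyl 2-methylbut-3-en-2-yl carbonate
Conditions: n-BuLi, THF, 0 °C; then Boc2O, 0 °C → rt
Reagents that add atoms: di-tert-butyl dicarbonate, CC(C)(C)OC(=O)OC(=O)OC(C)(C)C
Why: This is alkoxide acylation with Boc2O, the standard preparation of this reverse-prenyl donor.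

**Step 9**
Reactants: 8 4',7''-diol; 10 carbonate (2.4 equiv)
Product: 11 4',7''-bis-O-(1,1-dimethylallyl)-5'',4'''-di-O-acetyl-7-O-MOM-amentoflavone
Conditions: Pd(PPh3)4 (10 mol %), THF, 0–5 °C
Reagents that add atoms: compound 10, C=CC(C)(C)OC(=O)OC(C)(C)C (delivers C5H9 twice)
Why: This is a decarboxylative Tsuji–Trost O-allylation in which, at low temperature, phenoxide attacks the more substituted terminus of the π-prenyl-Pd to give the tertiary ether kinetically, and limiting the donor leaves the chelated 5-OH untouched.

**Step 10 (key step 2)**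
Reactants: 11 bis(1,1-dimethylallyl) ether
Product: 12 5',6''-diprenyl-5'',4'''-di-O-acetyl-7-O-MOM-amentoflavone
Conditions: PhNEt2, 130 °C, 3 h, Ar
Reagents that add atoms: none
Why: This is a double aromatic Claisen ([3,3] with allyl inversion, O–CMe2–CH=CH2 → C–CH2–CH=CMe2) in which shifts to C3' or C8'' (and onward Cope shifts to C1' or C4a'') hit substituted carbons and are reversible, so only C5' and C6'' can rearomatise and both prenyls land correctly in one operation; no stereocentre is formed.

**Step 11**
Reactants: 12 protected diprenyl biflavone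
Product: 13 dulcisbiflavonoid A (target)
Conditions: K2CO3, MeOH–THF, rt, 1 h (Ar); then 3 M aq HCl added to the same flask, 45 °C, about 1.5 h
Reagents that add atoms: none
Why: Zemplén-type methanolysis removes both aryl acetates and a brief acid acetal hydrolysis then removes the single MOM group, which is the standard final step for prenylated flavonoids and is kept short and mild to avoid chroman formation from prenyl and ortho-OH.

**Compound list**
| No. | Name | SMILES | Role |
|---|---|---|---|
| 1 | apigenin | O=c1cc(-c2ccc(O)cc2)oc2cc(O)cc(O)c12 | starting material |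
| 2 | apigenin triacetate | CC(=O)Oc1ccc(cc1)-c1cc(=O)c2c(OC(C)=O)cc(OC(C)=O)cc2o1 | intermediate |
| 3 | 5,4'-di-O-acetylapigenin | CC(=O)Oc1ccc(cc1)-c1cc(=O)c2c(OC(C)=O)cc(O)cc2o1 | intermediate |
| 4 | 8-iodo-5,4'-di-O-acetylapigenin | CC(=O)Oc1ccc(cc1)-c1cc(=O)c2c(OC(C)=O)cc(O)c(I)c2o1 | intermediate |
| 5 | 7-O-MOM-apigenin | COCOc1cc(O)c2c(=O)cc(-c3ccc(O)cc3)oc2c1 | intermediate |
| 6 | unsymmetrical tBu2Si bis(aryloxy)silane | CC(=O)Oc1ccc(cc1)-c1cc(=O)c2c(OC(C)=O)cc(O[Si](C(C)(C)C)(C(C)(C)C)Oc3ccc(cc3)-c3cc(=O)c4c(O)cc(OCOC)cc4o3)c(I)c2o1 | intermediate |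
| 7 | silylene-bridged amentoflavone derivative | CC(=O)Oc1ccc(cc1)-c1cc(=O)c2c(OC(C)=O)cc3O[Si](C(C)(C)C)(C(C)(C)C)Oc4ccc(cc4-c3c2o1)-c1cc(=O)c2c(O)cc(OCOC)cc2o1 | intermediate |
| 8 | 5'',4'''-di-O-acetyl-7-O-MOM-amentoflavone | COCOc1cc(O)c2c(=O)cc(oc2c1)-c1ccc(O)c(c1)-c1c(O)cc(OC(C)=O)c2c(=O)cc(oc12)-c1ccc(OC(C)=O)cc1 | intermediate |
| 9 | 2-methylbut-3-en-2-ol | CC(C)(O)C=C | starting material |
| 10 | tert-butyl 2-methylbut-3-en-2-yl carbonate | C=CC(C)(C)OC(=O)OC(C)(C)C | intermediate |
| 11 | 4',7''-bis(1,1-dimethylallyl) ether of 8 | COCOc1cc(O)c2c(=O)cc(oc2c1)-c1ccc(OC(C)(C)C=C)c(c1)-c1c(OC(C)(C)C=C)cc(OC(C)=O)c2c(=O)cc(oc12)-c1ccc(OC(C)=O)cc1 | intermediate |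
| 12 | 5',6''-diprenyl-5'',4'''-di-O-acetyl-7-O-MOM-amentoflavone | COCOc1cc(O)c2c(=O)cc(oc2c1)-c1cc(CC=C(C)C)c(O)c(c1)-c1c(O)c(CC=C(C)C)c(OC(C)=O)c2c(=O)cc(oc12)-c1ccc(OC(C)=O)cc1 | intermediate |
| 13 | dulcisbiflavonoid A (no stereodescriptors) | CC(C)=CCc1cc(-c2cc(=O)c3c(O)cc(O)cc3o2)cc(-c2c(O)c(CC=C(C)C)c(O)c3c(=O)cc(-c4ccc(O)cc4)oc23)c1O | target |

**Total steps:** 11. **Longest linear sequence:** 9 (steps 1, 2, 3, 5, 6, 7, 9, 10, 11).

**Steps most likely to fail**
1. **Step 6, tethered C–H arylation.** The risks are closure of a seven-membered ring at a hindered, electron-rich iodide, protodeiodination, and acyl scrambling. Fallback: drop the tether and the C–H partner. Protect the 7-OH of 4 as a TBS ether and join it by intermolecular Suzuki–Miyaura coupling to a 4'-O-TBS-3'-Bpin analogue of 5. That partner would be built de novo from 3-bromo-4-hydroxybenzaldehyde and 2-hydroxy-4,6-bis(MOM-oxy)acetophenone by aldol, oxidative cyclisation and Miyaura borylation. Fluoride then frees the same two axis-flanking phenols as in 8, and the endgame is unchanged.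
2. **Step 9, double tertiary ether formation on the two axis-flanking phenols.** The risks are low conversion, Pd-mediated leakage to linear O-prenyl ethers, and 5-O-alkylation. Fallback: O-allylate both phenols with allyl bromide and run the same axis-blocked double Claisen on the bis(allyl) ether. Both C-allyl groups are then converted to prenyl by double cross-metathesis with 2-methyl-2-butene (Grubbs II).
3. **Step 3, C8 versus C6 iodination.** Fallback: fix the iodine position before the pyranone exists. Iodinate a 2-hydroxy-4,6-dioxygenated acetophenone ortho to its chelated OH (position 3). Then aroylate with a protected 4-hydroxybenzoyl chloride and carry out Baker–Venkataraman rearrangement and cyclodehydration. The OH next to iodine becomes O1, so the halogen must end up at C8.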